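Atom labels used throughout: ring A is the ring that ends as the sulfate (C1′ on the oxygen to ring B, C2′ the oxygenated carbon, Br on C4′ and C6′). Ring B is the central ring (C1 on the oxygen to ring A, C2 on the oxygen to ring C, Br on C3, C4, C5, H on C6). Ring C is the 2,4-dibromophenyl ring.

## Analysis of the target

Bromoiesol A sulfate is a triaryl diether: three benzene rings joined by two diaryl ether oxygens, carrying seven bromines and one aryl hydrogen sulfate. Rings A and C are both 2,4-dibromophenoxy units, ring A with an extra oxygen on C2′ that is sulfated. Ring B is the crowded ring, with two adjacent aryloxy groups on C1 and C2, three contiguous bromines on C3–C5 and one hydrogen on C6. There are no stereocentres, and the hindered ether axes carry no element of chirality that needs control. The sensitive groups are the sulfate monoester, which is cleaved by acid and heat and so must come last, and the seven C–Br bonds, which rule out alkyllithium reagents, zerovalent palladium, catalytic hydrogenolysis and alkali metals on the brominated intermediates. The difficulty is regiochemical: all three rings are brominated aryl ethers, so bromination of a preformed triaryl diether cannot be steered, and ring B needs three adjacent bromines beside two different aryloxy groups. The strategy rests on reading ring B as a four-carbon unit C3–C6 that already holds the C4 and C5 bromines, closed by the two oxygen-bearing carbons C1 and C2. The first maps onto the symmetrical diene 9, the second onto the ketene acetal 6 that already carries ring A.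

## Retrosynthetic reasoning

**S–O bond of the sulfate (24 ⇒ 22).** The sulfate ester is the most fragile group and makes the molecule ionic, so it is removed first in the backward sense. All earlier steps then run on neutral phenols and ethers that can be chromatographed. The forward step is O-sulfation of the single free phenol of 22, through the salt 23.

**O–CH3 bond on ring A (22 ⇒ 20).** The ring A oxygen on C2′ is carried as a methyl ether so that, earlier in the route, the only free phenol is the one on C2 of ring B. The forward step has to cleave an alkyl aryl ether while leaving two diaryl ethers intact, which is a difference in mechanism (attack at an sp3 carbon, through borate 21) and not a matter of fine tuning.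

**Ring C–O bond (20 ⇒ 14 + 19).** The ether between C2 of ring B and ring C is cut on the ring C side. Ring C is the simplest aryl group in the molecule and can be delivered as an electrophile by the symmetrical iodonium salt 19, so no transition metal meets the C–Br bonds. Cutting on the ring B side would instead need an electrophilic pentasubstituted ring B.

**One C–I bond of the iodonium salt (19 ⇒ 15 + 16).** Salt 19 is cut at one of its two C–I bonds into arene 15 and aryl iodide 16, so that each aryl group has its own source. The forward reaction oxidises 16 at iodine to the diacetate 17, which substitutes 15 at C4, the position ortho to one bromine and para to the other. The hydrogensulfate 18 that results is exchanged to the chloride. The aryl iodide that the later O-arylation sets free is 16 again, so it can be recovered and returned to this step.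

**C3–Br bond (14 ⇒ 13).** The last bromine of ring B is put in by substitution while the C2 hydroxyl is still free. In 13 the position para to that hydroxyl (C5) is already brominated, so C3 is the only position the hydroxyl can activate, and C6 is left to the much weaker aryloxy group. For this reason the bromination precedes the O-arylation.

**C1–C6 and C2–C3 bonds of ring B (13 ⇒ 6 + 9).** This is the ring-forming disconnection. Cutting these two bonds leaves a four-carbon diene that holds the two bromines of C4 and C5 symmetrically, and a two-carbon unit in which C1 carries ring A and C2 is at the carboxylic acid oxidation level. The forward reaction must join the two in a (4+2) cycloaddition (10), extrude the sulfonyl bridge (11), and lose one silyloxy group with the hydrogen on C1 to give 12 and then 13. It yields the phenol on C2 beside the ring A ether, which is what the next two steps need.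

**Diene 9 (⇒ 7).** The dioxide is reached by oxidation at sulfur of thiophene 7, through S-oxide 8. No carbon–carbon bond is made and the bromine positions are fixed by the starting material.

**Ketene acetal 6 (⇒ 4 ⇒ 2 + 3; 2 ⇒ 1).** The two O–Si bonds are cut first, through silyl ester 5, giving acid 4. Acid 4 is cut at the O–CH2 bond into phenol 2 and acid 3, and 2 is cut at its C4–Br bond into 1. That bromination is unambiguous because it goes para to the free hydroxyl.

## Alternatives that were turned down

**Alternative 1:** Ring A is disconnected at C1′–C6′ and C2′–C3′. In the forward sense 3,5-dibromo-2-pyrone A1 would add to the alkynyl boronate A2, the pinacol boronate of the ethynyl ether of the ring B–C phenol. Loss of the lactone bridge by decarboxylation would then give aryl boronate A3 with boron on C2′. In its favour, the ring A bromines come from the pyrone without any electrophilic bromination. The boron is also a direct precursor of the C2′ oxygen, so the endgame is only oxidation and sulfation. On endgame length, and in avoiding a Lewis-acid demethylation, it is stronger than the chosen route. Against it, the hard part of the target is ring B, and this plan moves that problem unsolved into the phenol from which A2 is made. The usual ways to an aryl ethynyl ether and to its C-borylated form pass through lithium or magnesium acetylides and strong bases. These cannot be used beside five aryl bromides. Pyrone–alkyne cycloadditions also need prolonged heating, which a push–pull ynol ether boronate may not survive. The chosen strategy offers in its place a ring construction at the ring that is hard to substitute, and a precursor (6) made with nothing stronger than a silylamide base.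

**Alternative 2:** Ring B is disconnected at C2–C3 and C3–C4 as a one-carbon ring expansion. The silyl enol ether A4 of a 2-aryloxycyclopentanone would take up a dibromo-substituted carbene, and the siloxycyclopropane would open to the 2-bromocyclohexenone A5. In its favour, every operation is classical and the C3 bromine is placed by the carbene carbon itself. On that one bromine it is stronger than the chosen route, which relies on a directed substitution at C3. Against it, A5 is two oxidation levels below an arene and carries one of the three ring B bromines. It must still be dehydrogenated to a phenol and brominated twice, and the C4 bromination then competes with C6 with no strong directing group. The enol ether A4 must also be formed away from the more acidic α-aryloxy position. Only one skeletal bond of ring B is made for a long sequence. The chosen strategy delivers ring B aromatic, with C4 and C5 already brominated, in the ring-forming step.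

**Alternative 3:** Ring C is disconnected at C1–C2 and C5–C6 and grown on the ether oxygen of ring B. The ethynyl ether A6 would add to pyrone A1, and decarboxylative loss of the lactone bridge would give diaryl ether A7. In its favour, it replaces the O-arylation of a hindered phenol (step 8 here) by a cycloaddition in which the ether oxygen is already in place. On that point it is at least as strong as the chosen route. Against it, the ring-forming step is spent on the simplest ring of the molecule, which an inexpensive iodonium salt delivers in one step. The contiguous tribromo pattern of ring B in A6 would still have to be made by substitution chemistry with no obvious control. After A7 the ring A ether is still missing, and it would have to be formed by arylating a hindered phenol with an electron-rich, doubly ortho-substituted ring A donor, the least favourable kind of diaryl ether coupling. The chosen strategy has one easy ring C arylation and builds ring B around the ring A ether instead.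

Key step: step 5

Assumption: the target is taken as the free hydrogen sulfate as drawn; it would be released from its pyridinium salt only at the very end and kept cold, because aryl hydrogen sulfates slowly lose the sulfate group in acid.

## Route

Step 1
Reactants: 1 2-bromo-6-methoxyphenol
Product: 2 2,4-dibromo-6-methoxyphenol
Conditions: NBS (1.05 equiv), MeCN, 0 °C → rt
Reagents that add atoms: N-bromosuccinimide, O=C1CCC(=O)N1Br
Why: Electrophilic aromatic bromination; the free hydroxyl is the strongest donor and its para position is open, so substitution should go there and not to the positions governed by the methoxy group.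

Step 2
Reactants: 2 2,4-dibromo-6-methoxyphenol; 3 bromoacetic acid
Product: 4 2-(2,4-dibromo-6-methoxyphenoxy)acetic acid
Conditions: NaOH, H2O, 100 °C; then HCl to pH 1
Reagents that add atoms: none
Why: Williamson ether synthesis; the sodium phenoxide displaces bromide from sodium bromoacetate by SN2, the standard preparation of aryloxyacetic acids, and acidification liberates the acid.

Step 3
Reactants: 4 2-(2,4-dibromo-6-methoxyphenoxy)acetic acid
Product: 6 2-(2,4-dibromo-6-methoxyphenoxy)-1,1-bis(trimethylsilyloxy)ethene, via trimethylsilyl ester 5 (not isolated)
Conditions: HN(SiMe3)2 (0.6 equiv), Me3SiCl (cat.), CH2Cl2, 40 °C, evaporate; then LiN(SiMe3)2, Me3SiCl, THF, −78 °C → rt; filter under argon, use crude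
Reagents that add atoms: hexamethyldisilazane, C[Si](C)(C)N[Si](C)(C)C; chlorotrimethylsilane, C[Si](C)(C)Cl
Why: Silyl ester formation, then kinetic enolisation with in situ O-silylation, the enolisation used for α-alkoxy esters in Ireland–Claisen rearrangements. LiN(SiMe3)2 is chosen because it is too weak a base to remove the ring hydrogen between the two bromines, and two identical silyl groups make the alkene geometry irrelevant.

Step 4
Reactants: 7 3,4-dibromothiophene
Product: 9 3,4-dibromothiophene 1,1-dioxide, via 3,4-dibromothiophene 1-oxide 8 (not isolated)
Conditions: dimethyldioxirane (excess), acetone/CH2Cl2, −20 °C → rt; evaporate cold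
Reagents that add atoms: dimethyldioxirane, CC1(C)OO1
Why: Two successive oxygen transfers to sulfur from a neutral dioxirane; the non-aromatic S-oxide is oxidised faster than the thiophene, so the reaction should run through to the dioxide. The only by-product is acetone, so the electrophilic diene can be isolated without aqueous base.

Step 5
Reactants: 6 2-(2,4-dibromo-6-methoxyphenoxy)-1,1-bis(trimethylsilyloxy)ethene; 9 3,4-dibromothiophene 1,1-dioxide
Product: 13 4,5-dibromo-2-(2,4-dibromo-6-methoxyphenoxy)phenol, via sulfone-bridged cycloadduct 10 (not isolated), via cyclohexadiene bis-silyl ketal 11 (not isolated), via aryl trimethylsilyl ether 12 (not isolated)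
Conditions: 6 (1.5 equiv), slow addition of 9, toluene, 25 → 80 °C; then 1 M HCl, THF, rt
Reagents that add atoms: none
Why: Inverse-electron-demand Diels–Alder reaction: the low-lying LUMO of the sulfonyl diene 9 meets the HOMO of ketene acetal 6, and the two α-carbons of the dioxide bond to the alkene carbons, forming C1–C6 and C2–C3 in the bridged sulfone 10. Cheletropic loss of SO2 from 10 gives cyclohexadiene 11, in which C2 is a bis-silyl ketal and C1 carries the aryloxy group and one hydrogen. Ionisation of one silyloxy group of 11, thermally or on the acid work-up, gives a cation that is the σ-complex of the arene and loses the C1 proton, so that 1,2-elimination of Me3SiOH gives silyl ether 12, which the same acid hydrolyses to 13. The closest known reaction type is the cycloaddition of halogenated thiophene 1,1-dioxides to electron-rich alkenes with SO2 extrusion, together with the aromatisation of ketene acetal cycloadducts by loss of an alcohol. Ring B is closed by a bimolecular (4+2) annulation in which both new bonds form in the cycloaddition, and it becomes aromatic through the two extrusions. No stereocentre survives: the three in 10 and the one in 11 are erased on aromatisation, so no facial or endo/exo control is needed. The step needs no regiocontrol because 9 is symmetrical. The direction of aromatisation is fixed because the ketal carbon C2 bears no hydrogen, so the aryloxy group on C1 cannot be expelled, and cross-cycloaddition is favoured over self-dimerisation of 9 by keeping the electron-rich partner in excess and adding 9 slowly.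

Step 6
Reactants: 13 4,5-dibromo-2-(2,4-dibromo-6-methoxyphenoxy)phenol
Product: 14 2,3,4-tribromo-6-(2,4-dibromo-6-methoxyphenoxy)phenol
Conditions: NBS (1.05 equiv), iPr2NH (10 mol%), CH2Cl2, 0 °C → rt
Reagents that add atoms: N-bromosuccinimide, O=C1CCC(=O)N1Br
Why: Amine-mediated ortho-bromination of a phenol (electrophilic aromatic substitution through an N-bromoamine hydrogen-bonded to the hydroxyl). The para position C5 is already brominated, so C3 is the only position the hydroxyl activates. C6 and ring A are activated only by ether oxygens and deactivated by bromines, so they should not compete at one equivalent.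

Step 7
Reactants: 15 1,3-dibromobenzene; 16 2,4-dibromo-1-iodobenzene
Product: 19 bis(2,4-dibromophenyl)iodonium chloride, via diacetoxyiodoarene 17 (not isolated), via iodonium hydrogensulfate 18 (not isolated)
Conditions: 16, CH3CO3H (1.05 equiv), AcOH, 40 °C; then 15 (1.0 equiv), Ac2O, conc. H2SO4, 0 °C → rt; ice, then aq. NaCl
Reagents that add atoms: sodium chloride, [Na+].[Cl-]
Why: Peracid oxidation of the aryl iodide at iodine gives the (diacetoxyiodo)arene 17, and in strong acid this condenses with arene 15 by electrophilic aromatic substitution at C4, ortho to one bromine and para to the other, the classical acid-promoted route from a (diacetoxyiodo)arene and an arene to a diaryliodonium salt. One aryl group comes from each reactant and both are 2,4-dibromophenyl, so the salt is symmetrical. Chloride exchange precipitates it from the hydrogensulfate 18.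

Step 8
Reactants: 14 2,3,4-tribromo-6-(2,4-dibromo-6-methoxyphenoxy)phenol; 19 bis(2,4-dibromophenyl)iodonium chloride
Product: 20 1,2,3-tribromo-5-(2,4-dibromo-6-methoxyphenoxy)-4-(2,4-dibromophenoxy)benzene
Conditions: NaOH, H2O/1,4-dioxane, 80 °C
Reagents that add atoms: none
Why: Metal-free O-arylation of a phenoxide by a diaryliodonium salt (ligand exchange at iodine, then ligand coupling). Both aryl groups on iodine are the same, so only the 2,4-dibromophenyl group can be transferred, and its ortho bromine favours the coupling; the aryl iodide set free is 16 and can be returned to step 7. No transition metal that could insert into the C–Br bonds is present.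

Step 9
Reactants: 20 1,2,3-tribromo-5-(2,4-dibromo-6-methoxyphenoxy)-4-(2,4-dibromophenoxy)benzene
Product: 22 3,5-dibromo-2-[3,4,5-tribromo-2-(2,4-dibromophenoxy)phenoxy]phenol (bromoiesol A), via aryloxydibromoborane 21 (not isolated)
Conditions: BBr3, CH2Cl2, −78 °C → rt; then H2O
Reagents that add atoms: none
Why: Lewis-acid cleavage of an aryl methyl ether: boron coordinates the methoxy oxygen and bromide attacks the methyl carbon by SN2. The two diaryl ethers offer no sp3 carbon and should stay intact; hydrolysis of 21 gives the phenol.

Step 10
Reactants: 22 3,5-dibromo-2-[3,4,5-tribromo-2-(2,4-dibromophenoxy)phenoxy]phenol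
Product: 24 3,5-dibromo-2-[3,4,5-tribromo-2-(2,4-dibromophenoxy)phenoxy]phenyl hydrogen sulfate (bromoiesol A sulfate), via pyridinium aryl sulfate 23 (not isolated)
Conditions: SO3·pyridine, pyridine, 50 °C; evaporate; Dowex 50W (H+ form), MeOH/H2O, 0 °C; freeze-dry
Reagents that add atoms: sulfur trioxide–pyridine complex, O=S(=O)([O-])[n+]1ccccc1
Why: O-sulfation of a phenol with the amine complex of SO3 gives the pyridinium aryl sulfate. Brief cation exchange on a cold sulfonic acid resin should give the hydrogen sulfate without heating in acid.

## Compound list

1 | 2-bromo-6-methoxyphenol | COc1cccc(Br)c1O | starting material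
2 | 2,4-dibromo-6-methoxyphenol | COc1cc(Br)cc(Br)c1O | intermediate
3 | bromoacetic acid | OC(=O)CBr | starting material
4 | 2-(2,4-dibromo-6-methoxyphenoxy)acetic acid | COc1cc(Br)cc(Br)c1OCC(=O)O | intermediate
5 | trimethylsilyl 2-(2,4-dibromo-6-methoxyphenoxy)acetate | COc1cc(Br)cc(Br)c1OCC(=O)O[Si](C)(C)C | intermediate (not isolated)
6 | 2-(2,4-dibromo-6-methoxyphenoxy)-1,1-bis(trimethylsilyloxy)ethene | COc1cc(Br)cc(Br)c1OC=C(O[Si](C)(C)C)O[Si](C)(C)C | intermediate
7 | 3,4-dibromothiophene | Brc1cscc1Br | starting material
8 | 3,4-dibromothiophene 1-oxide | O=S1C=C(Br)C(Br)=C1 | intermediate (not isolated)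
9 | 3,4-dibromothiophene 1,1-dioxide | O=S1(=O)C=C(Br)C(Br)=C1 | intermediate
10 | 2,3-dibromo-5-(2,4-dibromo-6-methoxyphenoxy)-6,6-bis(trimethylsilyloxy)-7-thiabicyclo[2.2.1]hept-2-ene 7,7-dioxide (racemic, mixture of diastereomers; configuration not controlled and not needed) | O=S1(=O)C2C(Br)=C(Br)C1C(O[Si](C)(C)C)(O[Si](C)(C)C)C2Oc1c(Br)cc(Br)cc1OC | intermediate (not isolated)
11 | 2,3-dibromo-6-(2,4-dibromo-6-methoxyphenoxy)-5,5-bis(trimethylsilyloxy)cyclohexa-1,3-diene (racemic) | BrC1=CC(Oc2c(Br)cc(Br)cc2OC)C(O[Si](C)(C)C)(O[Si](C)(C)C)C=C1Br | intermediate (not isolated)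
12 | [4,5-dibromo-2-(2,4-dibromo-6-methoxyphenoxy)phenoxy]trimethylsilane | COc1cc(Br)cc(Br)c1Oc1cc(Br)c(Br)cc1O[Si](C)(C)C | intermediate (not isolated)
13 | 4,5-dibromo-2-(2,4-dibromo-6-methoxyphenoxy)phenol | COc1cc(Br)cc(Br)c1Oc1cc(Br)c(Br)cc1O | intermediate
14 | 2,3,4-tribromo-6-(2,4-dibromo-6-methoxyphenoxy)phenol | COc1cc(Br)cc(Br)c1Oc1cc(Br)c(Br)c(Br)c1O | intermediate
15 | 1,3-dibromobenzene | Brc1cccc(Br)c1 | starting material
16 | 2,4-dibromo-1-iodobenzene | Brc1ccc(I)c(Br)c1 | starting material
17 | 2,4-dibromo-1-(diacetoxyiodo)benzene | CC(=O)OI(OC(C)=O)c1ccc(Br)cc1Br | intermediate (not isolated)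
18 | bis(2,4-dibromophenyl)iodonium hydrogensulfate | Brc1ccc([I+]c2ccc(Br)cc2Br)c(Br)c1.OS(=O)(=O)[O-] | intermediate (not isolated)
19 | bis(2,4-dibromophenyl)iodonium chloride | Brc1ccc([I+]c2ccc(Br)cc2Br)c(Br)c1.[Cl-] | intermediate
20 | 1,2,3-tribromo-5-(2,4-dibromo-6-methoxyphenoxy)-4-(2,4-dibromophenoxy)benzene | COc1cc(Br)cc(Br)c1Oc1cc(Br)c(Br)c(Br)c1Oc1ccc(Br)cc1Br | intermediate
21 | dibromo{3,5-dibromo-2-[3,4,5-tribromo-2-(2,4-dibromophenoxy)phenoxy]phenoxy}borane | BrB(Br)Oc1cc(Br)cc(Br)c1Oc1cc(Br)c(Br)c(Br)c1Oc1ccc(Br)cc1Br | intermediate (not isolated)
22 | 3,5-dibromo-2-[3,4,5-tribromo-2-(2,4-dibromophenoxy)phenoxy]phenol (bromoiesol A) | Oc1cc(Br)cc(Br)c1Oc1cc(Br)c(Br)c(Br)c1Oc1ccc(Br)cc1Br | intermediate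
23 | pyridinium 3,5-dibromo-2-[3,4,5-tribromo-2-(2,4-dibromophenoxy)phenoxy]phenyl sulfate | [O-]S(=O)(=O)Oc1cc(Br)cc(Br)c1Oc1cc(Br)c(Br)c(Br)c1Oc1ccc(Br)cc1Br.c1cc[nH+]cc1 | intermediate (not isolated)
24 | 3,5-dibromo-2-[3,4,5-tribromo-2-(2,4-dibromophenoxy)phenoxy]phenyl hydrogen sulfate (bromoiesol A sulfate) | O=S(=O)(O)Oc1cc(Br)cc(Br)c1Oc1cc(Br)c(Br)c(Br)c1Oc1ccc(Br)cc1Br | target

## Step count and least certain steps

Total step count: 10. Longest linear sequence: 8 steps (steps 1, 2, 3, 5, 6, 8, 9, 10). Steps 4 and 7 are the two side branches.

**Step 5 (key step).** Three things are most likely to go wrong.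
- The cross-cycloaddition may be slow: the dienophile is trisubstituted and its aryloxy group is flanked by two ortho substituents, so self-dimerisation of the diene can overtake it.
- The addition may go stepwise and stop after the first bond. A conjugate addition of the ketene acetal to the vinyl sulfone with silyl transfer would give open-chain or four-membered adducts instead of the six-membered ring.
- The ketene acetal may be protodesilylated by traces of acid before it reacts.

Fallback: ring B is bought instead of built, which also removes the need for 6 and 9. It sets out from 2 and comes back at 13. Phenol 2 is combined with purchased 1,2-dibromo-4-fluoro-5-nitrobenzene F1 (K2CO3, DMF, 60 °C; nucleophilic aromatic substitution of the fluorine ortho to the nitro group) to give 1,5-dibromo-2-(4,5-dibromo-2-nitrophenoxy)-3-methoxybenzene F2. Reduction with Fe powder and NH4Cl in EtOH/H2O, which leaves C–Br bonds alone, gives 4,5-dibromo-2-(2,4-dibromo-6-methoxyphenoxy)aniline F3. Diazotisation (NaNO2, H2SO4, AcOH, 0 °C) gives 4,5-dibromo-2-(2,4-dibromo-6-methoxyphenoxy)benzenediazonium hydrogensulfate F4, and hydroxydediazoniation with Cu2O and Cu(NO3)2 in water at room temperature gives 13.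

**Step 4.** Oxygen transfer to the sulfur of an electron-poor thiophene is slow, and during the long reaction time the S-oxide 8 or the dioxide 9 may dimerise by cycloaddition with itself.

Fallback: the oxidation is done on a silyl-protected thiophene that is more electron-rich and cannot dimerise. It sets out from 7 and comes back at 9. Double α-deprotonation with LiN(iPr)2 in the presence of Me3SiCl (THF, −78 °C) gives 3,4-dibromo-2,5-bis(trimethylsilyl)thiophene F5. Oxidation with mCPBA in CH2Cl2 gives the stable 3,4-dibromo-2,5-bis(trimethylsilyl)thiophene 1,1-dioxide F6. Protodesilylation of the two α-silyl vinyl sulfone positions (KF, AcOH, wet MeCN, 0 °C) then releases 9 just before step 5.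

**Step 6.** Site selectivity may be lost. C3 lies between the hydroxyl and the C4 bromine and is the most hindered of the activated positions, so bromination at C6, on ring A, or overbromination may compete.

Fallback: the third bromine is carried in on the diene instead of being put on the arene. It sets out from 6 and comes back at 14. Purchased 2,3,4-tribromothiophene F7 is oxidised as in step 4 to 2,3,4-tribromothiophene 1,1-dioxide F8, which is combined with 6 as in step 5. The bridged adduct 1,2,3-tribromo-5-(2,4-dibromo-6-methoxyphenoxy)-6,6-bis(trimethylsilyloxy)-7-thiabicyclo[2.2.1]hept-2-ene 7,7-dioxide F9 loses SO2 to give 1,2,3-tribromo-5-(2,4-dibromo-6-methoxyphenoxy)-6,6-bis(trimethylsilyloxy)cyclohexa-1,3-diene F10. Silanol loss gives [2,3,4-tribromo-6-(2,4-dibromo-6-methoxyphenoxy)phenoxy]trimethylsilane F11, and acid hydrolysis gives 14 directly. The regiochemistry needed is the one expected if the nucleophilic aryloxy-bearing carbon of 6 attacks the unsubstituted, less hindered α-carbon of F8. It is not secured by symmetry, which is why this is the fallback and not the route.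

**Step 8.** Ligand coupling may be slow at a phenoxide that is flanked by a bromine and the ring A ether and made weakly nucleophilic by three bromines, so that hydroxide attack on the iodonium salt consumes the reagent.

Fallback: ring C is attached by nucleophilic aromatic substitution and its second bromine is introduced afterwards. It sets out from 14 and comes back at 20. Phenol 14 and purchased 2-bromo-1-fluoro-4-nitrobenzene F12 (K2CO3, DMF, 80 °C) give 1,2,3-tribromo-4-(2-bromo-4-nitrophenoxy)-5-(2,4-dibromo-6-methoxyphenoxy)benzene F13. Fe powder and NH4Cl in EtOH/H2O give 3-bromo-4-[2,3,4-tribromo-6-(2,4-dibromo-6-methoxyphenoxy)phenoxy]aniline F14. Diazotisation (NaNO2, HBr, AcOH, 0 °C) gives 3-bromo-4-[2,3,4-tribromo-6-(2,4-dibromo-6-methoxyphenoxy)phenoxy]benzenediazonium bromide F15, and a Sandmeyer reaction with CuBr at 60 °C gives 20.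

**Step 10.** Sulfation may be incomplete, and the S–O bond may be cleaved by acid while the free acid is released and concentrated; the lipophilic, ionic product is also hard to purify.

Fallback: the sulfate is carried as a neutral diester that can be chromatographed and is unmasked under neutral reducing conditions. It sets out from 22 and comes back at 24. Phenol 22 and 2,2,2-trichloroethyl chlorosulfate F16 (Et3N, DMAP, THF) give 3,5-dibromo-2-[3,4,5-tribromo-2-(2,4-dibromophenoxy)phenoxy]phenyl 2,2,2-trichloroethyl sulfate F17. Reductive fragmentation with Zn and HCO2NH4 in MeOH at room temperature, which should leave aryl bromides untouched, gives ammonium 3,5-dibromo-2-[3,4,5-tribromo-2-(2,4-dibromophenoxy)phenoxy]phenyl sulfate F18, and the cold cation exchange of step 10 gives 24.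

**Step 7.** The aryl–iodine coupling may stall: the electrophile derived from 17 has to substitute an arene that two bromines deactivate, and the iodane may be reduced back to 16 or consumed by the medium before substitution takes place.

Fallback: both aryl groups are taken from the arene and the iodine from an inorganic trivalent iodine electrophile, so no aryliodane is needed. It sets out from 15 and comes back at 19. I2 and KIO3 in conc. H2SO4 give iodosyl sulfate F19, a smaller and more electrophilic reagent than the aryliodane. Two molecules of 15 are substituted by it at C4 one after the other (0 °C → rt) to give the hydrogensulfate 18, and aq. NaCl precipitates 19.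

## Further compounds

F1 | step 5 | 1,2-dibromo-4-fluoro-5-nitrobenzene | O=[N+]([O-])c1cc(Br)c(Br)cc1F
F2 | step 5 | 1,5-dibromo-2-(4,5-dibromo-2-nitrophenoxy)-3-methoxybenzene | COc1cc(Br)cc(Br)c1Oc1cc(Br)c(Br)cc1[N+](=O)[O-]
F3 | step 5 | 4,5-dibromo-2-(2,4-dibromo-6-methoxyphenoxy)aniline | COc1cc(Br)cc(Br)c1Oc1cc(Br)c(Br)cc1N
F4 | step 5 | 4,5-dibromo-2-(2,4-dibromo-6-methoxyphenoxy)benzenediazonium hydrogensulfate | COc1cc(Br)cc(Br)c1Oc1cc(Br)c(Br)cc1[N+]#N.OS(=O)(=O)[O-]
F5 | step 4 | 3,4-dibromo-2,5-bis(trimethylsilyl)thiophene | C[Si](C)(C)c1sc([Si](C)(C)C)c(Br)c1Br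
F6 | step 4 | 3,4-dibromo-2,5-bis(trimethylsilyl)thiophene 1,1-dioxide | C[Si](C)(C)C1=C(Br)C(Br)=C([Si](C)(C)C)S1(=O)=O
F7 | step 6 | 2,3,4-tribromothiophene | Brc1csc(Br)c1Br
F8 | step 6 | 2,3,4-tribromothiophene 1,1-dioxide | O=S1(=O)C=C(Br)C(Br)=C1Br
F9 | step 6 | 1,2,3-tribromo-5-(2,4-dibromo-6-methoxyphenoxy)-6,6-bis(trimethylsilyloxy)-7-thiabicyclo[2.2.1]hept-2-ene 7,7-dioxide | O=S1(=O)C2(Br)C(Br)=C(Br)C1C(Oc1c(Br)cc(Br)cc1OC)C2(O[Si](C)(C)C)O[Si](C)(C)C
F10 | step 6 | 1,2,3-tribromo-5-(2,4-dibromo-6-methoxyphenoxy)-6,6-bis(trimethylsilyloxy)cyclohexa-1,3-diene | BrC1=C(Br)C(Br)=CC(Oc2c(Br)cc(Br)cc2OC)C1(O[Si](C)(C)C)O[Si](C)(C)C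
F11 | step 6 | [2,3,4-tribromo-6-(2,4-dibromo-6-methoxyphenoxy)phenoxy]trimethylsilane | COc1cc(Br)cc(Br)c1Oc1cc(Br)c(Br)c(Br)c1O[Si](C)(C)C
F12 | step 8 | 2-bromo-1-fluoro-4-nitrobenzene | O=[N+]([O-])c1ccc(F)c(Br)c1
F13 | step 8 | 1,2,3-tribromo-4-(2-bromo-4-nitrophenoxy)-5-(2,4-dibromo-6-methoxyphenoxy)benzene | COc1cc(Br)cc(Br)c1Oc1cc(Br)c(Br)c(Br)c1Oc1ccc(cc1Br)[N+](=O)[O-]
F14 | step 8 | 3-bromo-4-[2,3,4-tribromo-6-(2,4-dibromo-6-methoxyphenoxy)phenoxy]aniline | COc1cc(Br)cc(Br)c1Oc1cc(Br)c(Br)c(Br)c1Oc1ccc(N)cc1Br
F15 | step 8 | 3-bromo-4-[2,3,4-tribromo-6-(2,4-dibromo-6-methoxyphenoxy)phenoxy]benzenediazonium bromide | COc1cc(Br)cc(Br)c1Oc1cc(Br)c(Br)c(Br)c1Oc1ccc(cc1Br)[N+]#N.[Br-]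
F16 | step 10 | 2,2,2-trichloroethyl chlorosulfate | ClS(=O)(=O)OCC(Cl)(Cl)Cl
F17 | step 10 | 3,5-dibromo-2-[3,4,5-tribromo-2-(2,4-dibromophenoxy)phenoxy]phenyl 2,2,2-trichloroethyl sulfate | ClC(Cl)(Cl)COS(=O)(=O)Oc1cc(Br)cc(Br)c1Oc1cc(Br)c(Br)c(Br)c1Oc1ccc(Br)cc1Br
F18 | step 10 | ammonium 3,5-dibromo-2-[3,4,5-tribromo-2-(2,4-dibromophenoxy)phenoxy]phenyl sulfate | [NH4+].[O-]S(=O)(=O)Oc1cc(Br)cc(Br)c1Oc1cc(Br)c(Br)c(Br)c1Oc1ccc(Br)cc1Br
F19 | step 7 | iodosyl sulfate | O=IOS(=O)(=O)OI=O
A1 | alternative 1 | 3,5-dibromo-2H-pyran-2-one (3,5-dibromo-2-pyrone) | O=C1OC=C(Br)C=C1Br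
A2 | alternative 1 | 4,4,5,5-tetramethyl-2-{[3,4,5-tribromo-2-(2,4-dibromophenoxy)phenoxy]ethynyl}-1,3,2-dioxaborolane | CC1(C)OB(C#COc2cc(Br)c(Br)c(Br)c2Oc2ccc(Br)cc2Br)OC1(C)C
A3 | alternative 1 | 2-{3,5-dibromo-2-[3,4,5-tribromo-2-(2,4-dibromophenoxy)phenoxy]phenyl}-4,4,5,5-tetramethyl-1,3,2-dioxaborolane | CC1(C)OB(OC1(C)C)c1cc(Br)cc(Br)c1Oc1cc(Br)c(Br)c(Br)c1Oc1ccc(Br)cc1Br
A4 | alternative 2 | {[5-(2,4-dibromo-6-methoxyphenoxy)cyclopent-1-en-1-yl]oxy}trimethylsilane | COc1cc(Br)cc(Br)c1OC1CCC=C1O[Si](C)(C)C
A5 | alternative 2 | 2-bromo-6-(2,4-dibromo-6-methoxyphenoxy)cyclohex-2-en-1-one | COc1cc(Br)cc(Br)c1OC1CCC=C(Br)C1=O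
A6 | alternative 3 | 1,2,3-tribromo-4-(ethynyloxy)-5-methoxybenzene | COc1cc(Br)c(Br)c(Br)c1OC#C
A7 | alternative 3 | 1,2,3-tribromo-4-(2,4-dibromophenoxy)-5-methoxybenzene | COc1cc(Br)c(Br)c(Br)c1Oc1ccc(Br)cc1Br
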